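**Retrosynthetic overview**

1. The strategy rests on the benzene ring itself: its C3 (OH), C4 (OMe), C5 (OMe) and C6 (H) correspond one for one to the carbonyl carbon, the two methoxy-bearing sp2 carbons and the CHCl carbon of a four-membered cyclobutenone made from dimethyl squarate, while C1 (side chain) and C2 (H) are the two carbons of a 1,1-disubstituted alkenylstannane.
2. Last disconnection: arene C1–C6 (Stille coupling) and arene C2–C3 (6π electrocyclisation), leading back to 4-chloro-2,3-dimethoxycyclobutenone and the S 2-stannylpent-1-en-3-yl ester of the complete diester acid.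
3. Before that: the carbinol ester C–O bond, leading to (S)-2-(tributylstannyl)pent-1-en-3-ol (ynone transfer hydrogenation, then internal hydrostannation) and (Z)-2-(angeloyloxymethyl)but-2-enoic acid (from but-2-ynoate by syn-hydrostannation, iodination, hydroxymethylation and angeloylation).
4. Ring order: the acyclic diester chain is assembled completely first; the only ring, the benzene ring, is closed in the final operation from four cyclobutenone carbons and two alkene carbons.

Key step: step 15

Remark: the sense of induction in step 3 is assigned by analogy with aryl ketones (the alkynyl group taking the place of the aryl group), so the (S,S) ligand is specified for the S carbinol; the mirror-image ligand would be used if the opposite sense were found.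

**Route**

Step 1
Reactants: 1 trimethylsilylacetylene; 2 propanal
Product: 4 racemic 1-(trimethylsilyl)pent-1-yn-3-ol, via lithium (trimethylsilyl)acetylide 3 (not isolated)
Conditions: n-BuLi, THF, −78 °C; then 2, −78 to 0 °C; H2O quench
Reagents that add atoms: none
Why: Deprotonation of the terminal alkyne and 1,2-addition of the lithium acetylide to the aldehyde (acetylide addition) should give the propargylic alcohol, the silyl group keeping the alkyne terminus masked.

Step 2
Reactants: 4 racemic 1-(trimethylsilyl)pent-1-yn-3-ol
Product: 5 1-(trimethylsilyl)pent-1-yn-3-one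
Conditions: Dess–Martin periodinane, CH2Cl2, 0 °C to rt
Reagents that add atoms: none
Why: Dess–Martin oxidation of a secondary propargylic alcohol is mild and should deliver the ynone without touching the C–Si bond.

Step 3
Reactants: 5 1-(trimethylsilyl)pent-1-yn-3-one
Product: 6 (S)-1-(trimethylsilyl)pent-1-yn-3-ol
Conditions: Ru[(S,S)-TsDPEN](p-cymene) (0.5 mol %), i-PrOH, rt
Reagents that add atoms: none
Why: Noyori asymmetric transfer hydrogenation of an alkynyl ketone, in which the ruthenium hydride and the ligand NH deliver hydrogen to one carbonyl face under catalyst control, should set the S carbinol centre with high enantioselectivity and leave the alkyne unreduced.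

Step 4
Reactants: 6 (S)-1-(trimethylsilyl)pent-1-yn-3-ol
Product: 7 (S)-pent-1-yn-3-ol
Conditions: K2CO3 (cat.), MeOH, rt; extraction into Et2O, careful concentration, solvent switch to THF (volatile, carried as a solution)
Reagents that add atoms: none
Why: Base-mediated methanolysis of the alkynyl C–Si bond (protodesilylation) frees the terminal alkyne and does not involve the carbinol centre.

Step 5
Reactants: 7 (S)-pent-1-yn-3-ol
Product: 8 (S)-2-(tributylstannyl)pent-1-en-3-ol
Conditions: Bu3SnH, Mo(CO)3(CNtBu)3 (2 mol %), hydroquinone (cat.), THF, 55 °C; chromatography on Et3N-deactivated silica to remove any distal stannane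
Reagents that add atoms: tributyltin hydride, CCCC[SnH](CCCC)CCCC
Why: Molybdenum-catalysed hydrostannation of a terminal propargylic alcohol is a syn addition that should place tin on the internal carbon, the radical inhibitor suppressing the distal radical pathway, and no bond to the stereocentre is affected.

Step 6
Reactants: 9 but-2-ynoic acid
Product: 10 tert-butyl but-2-ynoate
Conditions: isobutene, H2SO4 (cat.), CH2Cl2, −20 °C to rt, sealed vessel
Reagents that add atoms: 2-methylpropene (isobutene), CC(C)=C
Why: Acid-catalysed addition of the carboxylic acid to isobutene (tert-butyl ester formation) installs an ester that can later be removed by acid in the presence of the other two esters.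

Step 7
Reactants: 10 tert-butyl but-2-ynoate
Product: 11 tert-butyl (E)-2-(tributylstannyl)but-2-enoate
Conditions: Bu3SnH (slow addition), Pd(PPh3)4 (2 mol %), THF, 0 °C to rt
Reagents that add atoms: tributyltin hydride, CCCC[SnH](CCCC)CCCC
Why: Palladium-catalysed hydrostannation of a 2-alkynoate is a syn addition with tin delivered alpha to the ester, which fixes the methyl group cis to the ester.

Step 8
Reactants: 11 tert-butyl (E)-2-(tributylstannyl)but-2-enoate
Product: 12 tert-butyl (E)-2-iodobut-2-enoate
Conditions: I2 (1.0 equiv), CH2Cl2, 0 °C, dark
Reagents that add atoms: iodine, II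
Why: Iododestannylation is an electrophilic ipso substitution at the alkenyl carbon that proceeds with retention of alkene geometry; light and excess iodine are excluded to avoid isomerisation.

Step 9
Reactants: 12 tert-butyl (E)-2-iodobut-2-enoate
Product: 13 tert-butyl (Z)-2-(hydroxymethyl)but-2-enoate
Conditions: Bu3SnCH2OH, Pd(PPh3)4 (5 mol %), dioxane, 80 °C
Reagents that add atoms: (tributylstannyl)methanol, OC[Sn](CCCC)(CCCC)CCCC
Why: Stille coupling with (tributylstannyl)methanol (hydroxymethylation of an alkenyl iodide) transfers CH2OH with retention, so the methyl group stays cis to the ester and the Z hydroxymethyl enoate results.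

Step 10
Reactants: 13 tert-butyl (Z)-2-(hydroxymethyl)but-2-enoate; 14 angelic acid [(Z)-2-methylbut-2-enoic acid]
Product: 16 tert-butyl (Z)-2-(angeloyloxymethyl)but-2-enoate, via angeloyl 2,4,6-trichlorobenzoyl anhydride 15 (not isolated)
Conditions: 14, 2,4,6-Cl3C6H2COCl, Et3N, toluene, rt; then 13, toluene, 75 °C (no DMAP)
Reagents that add atoms: none
Why: Yamaguchi mixed-anhydride esterification, in which the primary alcohol attacks the unshielded angeloyl carbonyl; leaving out the nucleophilic catalyst should avoid angelate-to-tiglate isomerisation and SN2' attack on the newly formed allylic ester.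

Step 11
Reactants: 16 tert-butyl (Z)-2-(angeloyloxymethyl)but-2-enoate
Product: 17 (Z)-2-(angeloyloxymethyl)but-2-enoic acid
Conditions: TFA, CH2Cl2 (1:4), 0 °C to rt; toluene azeotrope
Reagents that add atoms: none
Why: Acidolysis of the tert-butyl ester (loss of isobutene through the tert-butyl cation) frees the acid, while the two enoate esters and both Z alkenes are expected to be stable to anhydrous acid at room temperature.

Step 12
Reactants: 17 (Z)-2-(angeloyloxymethyl)but-2-enoic acid; 8 (S)-2-(tributylstannyl)pent-1-en-3-ol
Product: 19 (S)-2-(tributylstannyl)pent-1-en-3-yl (Z)-2-(angeloyloxymethyl)but-2-enoate, via 2,4,6-trichlorobenzoyl mixed anhydride 18 (not isolated)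
Conditions: 17, 2,4,6-Cl3C6H2COCl, Et3N, toluene, rt; then 8, Et3N (excess), toluene, 75 °C (no DMAP)
Reagents that add atoms: none
Why: Yamaguchi-type acylation by the preformed mixed anhydride forms the ester at the acyl carbon, so the carbinol C–O bond is untouched and the S configuration is retained, while the amine buffers the 2,4,6-trichlorobenzoic acid that would otherwise protodestannylate the alkenylstannane.

Step 13
Reactants: 20 dimethyl squarate (3,4-dimethoxycyclobut-3-ene-1,2-dione)
Product: 21 racemic 4-hydroxy-2,3-dimethoxycyclobut-2-en-1-one
Conditions: LiAlH(OtBu)3 (1.0 equiv), THF, −78 to −40 °C; pH 7 buffer work-up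
Reagents that add atoms: none
Why: Mono-1,2-reduction of one of the two equivalent carbonyls by a bulky, mild aluminium hydride should stop at the hydroxycyclobutenone, whose remaining carbonyl is a less electrophilic vinylogous ester; neutral work-up avoids acid-promoted collapse to the methoxycyclobutenedione.

Step 14
Reactants: 21 racemic 4-hydroxy-2,3-dimethoxycyclobut-2-en-1-one
Product: 22 racemic 4-chloro-2,3-dimethoxycyclobut-2-en-1-one
Conditions: 1-chloro-N,N,2-trimethylprop-1-en-1-amine (1.0 equiv), CH2Cl2, 0 °C; concentrated cold and used at once
Reagents that add atoms: 1-chloro-N,N,2-trimethylprop-1-en-1-amine, CC(C)=C(Cl)N(C)C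
Why: Deoxychlorination with an alpha-chloroenamine passes through an alkoxyiminium chloride that collapses to the alkyl chloride and a neutral amide, so no acid is generated that could destroy the acid-labile hydroxy compound or the product.

Step 15
Reactants: 19 (S)-2-(tributylstannyl)pent-1-en-3-yl (Z)-2-(angeloyloxymethyl)but-2-enoate; 22 racemic 4-chloro-2,3-dimethoxycyclobut-2-en-1-one
Product: 26 (S)-1-(3-hydroxy-4,5-dimethoxyphenyl)propyl (Z)-2-(angeloyloxymethyl)but-2-enoate (target CNP0282120.1), via 4-alkenylcyclobutenone 23 (not isolated), via dienylketene 24 (not isolated), via cyclohexa-2,4-dienone 25 (not isolated)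
Conditions: PdCl2(PhCN)2 (5 mol %), tri(2-furyl)phosphine (10 mol %), dioxane, 50 °C; then 100 °C
Reagents that add atoms: none
Why: Zerovalent palladium, formed in the flask from the divalent precatalyst and the stannane, inserts into the doubly activated C4–Cl bond of 22, the alkenyl group is transferred from tin, and reductive elimination at the CH terminus gives 23, in which the formerly stannylated alkene carbon is bonded to the former chlorine-bearing carbon (arene C1–C6 bond). On heating, 23 opens by conrotatory 4π electrocyclic cleavage of the bond between the carbonyl carbon and C4 to dienylketene 24, and the isomer with the alkenyl group cis to the ketene closes the benzene ring by a thermal disrotatory 6π electrocyclisation that joins the ketene carbon to the terminal CH2 (arene C2–C3 bond), after which the CH2 of cyclohexadienone 25 enolises irreversibly to the phenol. The closest known reaction type is the palladium-catalysed coupling of 4-chlorocyclobutenones with alkenylstannanes followed by thermal ring expansion to phenols (cyclobutenone benzannulation). No stereocentre is created: C4 of the cyclobutenone ends as an aromatic CH, and the S carbinol carbon, to which no bond is broken, is carried through unchanged. The regiochemistry follows from tin sitting on the internal alkene carbon (side chain meta to the new OH) and from coupling at the unsubstituted CH terminus of the oxocyclobutenyl palladium intermediate and not at its methoxy-bearing terminus, so the former carbonyl oxygen becomes the lone OH next to the two squarate-derived methoxy groups. The step needs insertion into C–Cl to outrun ionisation of the two allylic carboxylates of 19, which the far more reactive C–Cl bond, the weakly donating tri(2-furyl)phosphine, the apolar solvent and the absence of added halide or base should secure, and the neutral medium should leave both Z enoates unchanged.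

**Compound list**

1 | trimethylsilylacetylene | C#C[Si](C)(C)C | starting material
2 | propanal | CCC=O | starting material
3 | lithium (trimethylsilyl)acetylide | [Li]C#C[Si](C)(C)C | intermediate
4 | racemic 1-(trimethylsilyl)pent-1-yn-3-ol | CCC(O)C#C[Si](C)(C)C | intermediate
5 | 1-(trimethylsilyl)pent-1-yn-3-one | CCC(=O)C#C[Si](C)(C)C | intermediate
6 | (S)-1-(trimethylsilyl)pent-1-yn-3-ol | CC[C@H](O)C#C[Si](C)(C)C | intermediate
7 | (S)-pent-1-yn-3-ol | CC[C@H](O)C#C | intermediate
8 | (S)-2-(tributylstannyl)pent-1-en-3-ol | CC[C@H](O)C(=C)[Sn](CCCC)(CCCC)CCCC | intermediate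
9 | but-2-ynoic acid | CC#CC(=O)O | starting material
10 | tert-butyl but-2-ynoate | CC#CC(=O)OC(C)(C)C | intermediate
11 | tert-butyl (E)-2-(tributylstannyl)but-2-enoate (methyl cis to the ester) | C/C=C(/[Sn](CCCC)(CCCC)CCCC)C(=O)OC(C)(C)C | intermediate
12 | tert-butyl (E)-2-iodobut-2-enoate (methyl cis to the ester) | C/C=C(/I)C(=O)OC(C)(C)C | intermediate
13 | tert-butyl (Z)-2-(hydroxymethyl)but-2-enoate | OC/C(=C/C)C(=O)OC(C)(C)C | intermediate
14 | angelic acid, (Z)-2-methylbut-2-enoic acid | C/C=C(/C)C(=O)O | starting material
15 | angeloyl 2,4,6-trichlorobenzoyl anhydride | C/C=C(/C)C(=O)OC(=O)c1c(Cl)cc(Cl)cc1Cl | intermediate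
16 | tert-butyl (Z)-2-(angeloyloxymethyl)but-2-enoate | C/C=C(/C)C(=O)OC/C(=C/C)C(=O)OC(C)(C)C | intermediate
17 | (Z)-2-(angeloyloxymethyl)but-2-enoic acid | C/C=C(/C)C(=O)OC/C(=C/C)C(=O)O | intermediate
18 | mixed anhydride of 17 with 2,4,6-trichlorobenzoic acid | C/C=C(/C)C(=O)OC/C(=C/C)C(=O)OC(=O)c1c(Cl)cc(Cl)cc1Cl | intermediate
19 | (S)-2-(tributylstannyl)pent-1-en-3-yl (Z)-2-(angeloyloxymethyl)but-2-enoate | C/C=C(/C)C(=O)OC/C(=C/C)C(=O)O[C@@H](CC)C(=C)[Sn](CCCC)(CCCC)CCCC | intermediate
20 | dimethyl squarate | COC1=C(OC)C(=O)C1=O | starting material
21 | racemic 4-hydroxy-2,3-dimethoxycyclobut-2-en-1-one | COC1=C(OC)C(O)C1=O | intermediate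
22 | racemic 4-chloro-2,3-dimethoxycyclobut-2-en-1-one | COC1=C(OC)C(Cl)C1=O | intermediate
23 | (S)-2-(2,3-dimethoxy-4-oxocyclobut-2-en-1-yl)pent-1-en-3-yl (Z)-2-(angeloyloxymethyl)but-2-enoate (both epimers at the ring CH) | C/C=C(/C)C(=O)OC/C(=C/C)C(=O)O[C@@H](CC)C(=C)C1C(OC)=C(OC)C1=O | intermediate
24 | dienylketene O=C=C(OMe)–C(OMe)=CH–C(=CH2)–CH(Et)O-acyl, S at the carbinol, alkenyl group cis to the ketene-bearing carbon | C/C=C(/C)C(=O)OC/C(=C/C)C(=O)O[C@@H](CC)C(=C)/C=C(OC)\C(OC)=C=O | intermediate
25 | (S)-1-(3,4-dimethoxy-5-oxocyclohexa-1,3-dien-1-yl)propyl (Z)-2-(angeloyloxymethyl)but-2-enoate | C/C=C(/C)C(=O)OC/C(=C/C)C(=O)O[C@@H](CC)C1=CC(OC)=C(OC)C(=O)C1 | intermediate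
26 | (S)-1-(3-hydroxy-4,5-dimethoxyphenyl)propyl (Z)-2-(angeloyloxymethyl)but-2-enoate, CNP0282120.1 | C/C=C(/C)C(=O)OC/C(=C/C)C(=O)O[C@@H](CC)c1cc(O)c(OC)c(OC)c1 | target

**Step count**

Total steps: 15. Longest linear sequence: 8 steps (steps 6, 7, 8, 9, 10, 11, 12 and 15, from but-2-ynoic acid).

**Three steps most likely to fail**

1. Step 15. What may go wrong: zerovalent palladium ionises the allylic carboxylates of 19 instead of, or alongside, the C–Cl bond, which would scramble or remove ester groups and erode the Z geometry of the central alkene through a π-allyl intermediate. Carboxylate could also be lost by β-elimination after transmetalation, the stannane could be protodestannylated, or 22 could decompose before coupling. Fallback: the arene is bought instead of built, and the route is rejoined from acid 17 through its mixed anhydride 18. Commercial 3-hydroxy-4,5-dimethoxybenzaldehyde F1 would be silylated (TBSCl, imidazole, DMF) to 3-(tert-butyldimethylsilyloxy)-4,5-dimethoxybenzaldehyde F2. Enantioselective addition of Et2Zn catalysed by (2S)-(−)-3-exo-(dimethylamino)isoborneol (toluene, 0 °C), the ligand enantiomer that delivers S carbinols from aromatic aldehydes, should give (S)-1-[3-(tert-butyldimethylsilyloxy)-4,5-dimethoxyphenyl]propan-1-ol F3. Acylation of F3 with 18 under the conditions of step 12 would give the silyl-protected ester F4, and buffered desilylation (TBAF, AcOH, THF, 0 °C) would return to the route at 26.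

2. Step 14. What may go wrong: the chloride ionises as it forms or on concentration, with assistance from the 2-methoxy group, and loses methyl chloride to give the methoxycyclobutenedione; the hydroxy compound may also collapse the same way. Fallback: a leaving group that does not ionise spontaneously. Starting from 21, methyl chloroformate and pyridine (CH2Cl2, −20 °C) should give the isolable 2,3-dimethoxy-4-oxocyclobut-2-en-1-yl methyl carbonate F5. Decarboxylative coupling of F5 with stannane 19 under zerovalent palladium (Pd2(dba)3, tri(2-furyl)phosphine, THF, 50 °C) is a known allylic carbonate–organostannane coupling, in which the released methoxide activates tin. It would rejoin the route at the 4-alkenylcyclobutenone 23, which is then heated to 26 as in step 15.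

3. Step 12. What may go wrong: acylation of the hindered carbinol next to the tributylstannyl group is slow, leaving time for protodestannylation, Z to E isomerisation of the activated enoyl group, or SN2' loss of angelate. Fallback: acylate before the tin is introduced. Starting from the unhindered propargylic alcohol 7 and mixed anhydride 18 (Et3N, toluene, 75 °C, no DMAP), the ester (S)-pent-1-yn-3-yl (Z)-2-(angeloyloxymethyl)but-2-enoate F6 would be formed. Molybdenum-catalysed hydrostannation of F6 (Bu3SnH, Mo(CO)3(CNtBu)3, hydroquinone, THF, 55 °C), propargylic esters being the substrates that give the highest internal selectivity, would rejoin the route at 19.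

**Further compounds**

F1 | step 15 | 3-hydroxy-4,5-dimethoxybenzaldehyde | O=Cc1cc(O)c(OC)c(OC)c1
F2 | step 15 | 3-(tert-butyldimethylsilyloxy)-4,5-dimethoxybenzaldehyde | O=Cc1cc(O[Si](C)(C)C(C)(C)C)c(OC)c(OC)c1
F3 | step 15 | (S)-1-[3-(tert-butyldimethylsilyloxy)-4,5-dimethoxyphenyl]propan-1-ol | CC[C@H](O)c1cc(O[Si](C)(C)C(C)(C)C)c(OC)c(OC)c1
F4 | step 15 | (S)-1-[3-(tert-butyldimethylsilyloxy)-4,5-dimethoxyphenyl]propyl (Z)-2-(angeloyloxymethyl)but-2-enoate | C/C=C(/C)C(=O)OC/C(=C/C)C(=O)O[C@@H](CC)c1cc(O[Si](C)(C)C(C)(C)C)c(OC)c(OC)c1
F5 | step 14 | 2,3-dimethoxy-4-oxocyclobut-2-en-1-yl methyl carbonate (racemic) | COC(=O)OC1C(OC)=C(OC)C1=O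
F6 | step 12 | (S)-pent-1-yn-3-yl (Z)-2-(angeloyloxymethyl)but-2-enoate | C/C=C(/C)C(=O)OC/C(=C/C)C(=O)O[C@@H](CC)C#C
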